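(All runs stem from a simulated flask for an exercise; the scatter is artificial.)

Amounts first: the flask charges 15 mM of substrate and 2.50 equiv of coupling partner, so its partner concentration B is 37.5 mM. Of coupling partner, the earlier run ash holds 25.0 mM, the run larch 55.0 mM and the run alder 75.0 mM. Partner is charged in excess, so target formation is reckoned as pseudo-first-order in substrate, with a gain that grows with B.

| flask | substrate | coupling partner | remark | time |
|---|---|---|---|---|
| ash | 10 mM | 2.5 equiv | run made earlier |  |
| larch | 22 mM | 2.5 equiv | run made earlier |  |
| alder | 15 mM | 5 equiv | run made earlier |  |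
| flask | 15 mM | 2.50 equiv |  | 2.0 h |

- when, up to 2.0 h, the flask holds most target
- the amount of target, in percent of the substrate charged, at that time

- ash (time / min: target / %, substrate / %): 3.00: 6.3, 76.4; 8.00: 10.0, 51.8; 25.0: 8.1, 18.6; 80.0: 0.8, 1.9
- larch (time / min: target / %, substrate / %): 3.00: 12.3, 71.4; 8.00: 19.3, 45.1; 25.0: 15.4, 19.1; 80.0: 2.8, 2.4
- alder (time / min: target / %, substrate / %): 3.00: 16.5, 67.6; 8.00: 23.7, 41.8; 25.0: 20.0, 17.9; 80.0: 3.2, 3.8

(each reading ± 0.5 percentage points)

Each run reads highest at 8.00 min. Let g be that reading, as a fraction of substrate charged, divided by B. Ash gives g = 4.00 M⁻¹, the yield per partner; larch gives 3.51 M⁻¹ and alder 3.16 M⁻¹.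

My own reckoning has two ways to the flask's height. Alder has the flask's substrate charge, and its g times the flask's B gives 11.8 %. Interpolating g in B between ash and larch gives 3.80 M⁻¹, hence 14.2 %. They part, and alder cheats: g falls as B rises, and alder's B is twice the flask's. I commit to 14.2 % for the height, an estimate built on readings at 8.00 min, and a reading need not catch the peak.

The forecast gives 14.5 % at 0.18 h, adding “The peak is broad, so its time is less certain than its height.”

The flask peaks at 0.190 h with 14.7 % of target, a g of 3.92 M⁻¹, while side product already stands at 46.4 %.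

    substrate → side product (k = 0.0653 min⁻¹)
    substrate + coupling partner ⇌ target (K = 10.7 M⁻¹, k = 1.04 M⁻¹ min⁻¹)

A neighbouring flask charges 6.0 mM of substrate at the same equivalents, so its B is 15.0 mM. The line through ash and larch extends to g = 4.16 M⁻¹, which gives 6.24 %. That neighbour reaches 6.55 %. At 2.00 h it holds 0.0525 % of target and 99.8 % of side product.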